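**Plan**
Numbering: ring A has C1 (CH2O-acyl), C3 (OMe), C5 (OH), C6 (O-aryl); ring B has C1′ (O), C3′ (OH), C5′ (CH3).
Retrosynthesis: the palmitate C(=O)–O bond is cut first, then ring B is dismantled at C2′–C3′, C1′–C6′ and C3′–C4′. This leaves a ring-A aryl ethynyl ether (C1′, C2′) and 3-methylcyclobutenone (C3′–C6′ plus CH3); the ethynyl C–O bond goes back to a C6 phenol and trichloroethylene.
Enabling feature: ring B is a 1,3,5-trisubstituted benzene with oxygen on C1′ and C3′ and CH3 on C5′. This is the resorcinol monoether pattern that a vinylketene/ynol ether benzannulation delivers, so the di-ortho-flanked C6–O–C1′ ether is never made by aryl C–O coupling.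
Forward: ring A is bought as 2-hydroxy-4-methoxybenzaldehyde and re-oxygenated (Dakin-type oxidation, ortho-formylation, reduction). Its C6 oxygen becomes an ethynyl ether, ring B is grown on that oxygen, the benzyl and silyl groups are removed, and the C16 chain is joined last by a lipase.
Stereochemistry: none has to be set.

Key step: step 10

Remark: the target contains no stereocentre and no stereogenic double bond, so it is one achiral compound and the route needs no stereocontrol.

**Route**

Step 1
Reactants: 1 2-hydroxy-4-methoxybenzaldehyde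
Product: 2 2-(benzyloxy)-4-methoxybenzaldehyde
Conditions: BnBr, K2CO3, DMF, rt
Reagents that add atoms: benzyl bromide, BrCc1ccccc1
Why: Williamson etherification of the phenol; benzyl is chosen for this oxygen (the later C5–OH) because, unlike a phenolic silyl group, it cannot migrate to the neighbouring phenoxide in step 6 and it is inert to n-BuLi at low temperature and to heating.

Step 2
Reactants: 2 2-(benzyloxy)-4-methoxybenzaldehyde
Product: 4 2-(benzyloxy)-4-methoxyphenol, via aryl formate 3 (not isolated)
Conditions: mCPBA, CH2Cl2, 0 °C to rt; then K2CO3 (cat.), MeOH, rt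
Reagents that add atoms: 3-chloroperoxybenzoic acid, OOC(=O)c1cccc(Cl)c1
Why: Baeyer–Villiger (Dakin-type) oxidation, in which the ortho/para-dialkoxyaryl group migrates in preference to hydride to give the aryl formate, which is methanolysed to the phenol.

Step 3
Reactants: 4 2-(benzyloxy)-4-methoxyphenol
Product: 5 3-(benzyloxy)-2-hydroxy-5-methoxybenzaldehyde
Conditions: MgCl2, Et3N, (CH2O)n, MeCN, reflux
Reagents that add atoms: paraformaldehyde (as formaldehyde), C=O
Why: magnesium-mediated ortho-formylation of phenols (Casnati–Skattebøl), which can only occur at the single free ortho position because the other ortho and the para positions carry OBn and OMe.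

Step 4
Reactants: 5 3-(benzyloxy)-2-hydroxy-5-methoxybenzaldehyde
Product: 6 2-(benzyloxy)-6-(hydroxymethyl)-4-methoxyphenol
Conditions: NaBH4, MeOH, 0 °C
Reagents that add atoms: none
Why: borohydride reduction of the salicylaldehyde to the salicyl alcohol, with no other reducible group present.

Step 5
Reactants: 6 2-(benzyloxy)-6-(hydroxymethyl)-4-methoxyphenol
Product: 7 2-(benzyloxy)-6-{[(tert-butyldimethylsilyl)oxy]methyl}-4-methoxyphenol
Conditions: TBSCl (1.05 equiv), imidazole, CH2Cl2, 0 °C
Reagents that add atoms: tert-butyldimethylsilyl chloride, CC(C)(C)[Si](C)(C)Cl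
Why: silylation is selective for the primary benzylic alcohol, as is known for salicyl alcohols, and here the phenol is additionally flanked by two ortho substituents.

Step 6
Reactants: 7 2-(benzyloxy)-6-{[(tert-butyldimethylsilyl)oxy]methyl}-4-methoxyphenol; 8 trichloroethylene
Product: 9 {[3-(benzyloxy)-2-{[(E)-1,2-dichloroethenyl]oxy}-5-methoxyphenyl]methoxy}(tert-butyl)dimethylsilane
Conditions: K2CO3, DMF, 70 °C
Reagents that add atoms: none
Why: base-mediated anti addition of the phenoxide to dichloroacetylene generated in situ from trichloroethylene, the standard entry to aryl 1,2-dichlorovinyl ethers; the alkyl silyl ether and the benzyl ether are stable to K2CO3/DMF.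

Step 7
Reactants: 9 {[3-(benzyloxy)-2-{[(E)-1,2-dichloroethenyl]oxy}-5-methoxyphenyl]methoxy}(tert-butyl)dimethylsilane
Product: 12 {[3-(benzyloxy)-2-(ethynyloxy)-5-methoxyphenyl]methoxy}(tert-butyl)dimethylsilane, via chloroethynyl ether 10 (not isolated), via lithium aryloxyacetylide 11 (not isolated)
Conditions: n-BuLi (2.3 equiv), Et2O, −78 to −40 °C; then H2O, −78 °C; cold work-up, toluene solution used at once
Reagents that add atoms: none
Why: the known conversion of dichlorovinyl ethers into alkynyl ethers, in which n-BuLi eliminates LiCl to the chloroalkyne, chlorine–lithium exchange gives the acetylide and cold protonation gives the terminal ynol ether, which has no β-hydrogen for a retro-ene loss of ketene.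

Step 8
Reactants: 13 propyne
Product: 14 4,4-dichloro-3-methylcyclobut-2-en-1-one
Conditions: Cl3CCOCl, Zn(Cu), Et2O/DME, 0 °C to rt, excess propyne under a cold condenser
Reagents that add atoms: trichloroacetyl chloride, ClC(Cl)(Cl)C(Cl)=O
Why: ketene–alkyne [2+2] cycloaddition of dichloroketene formed in situ, with the ketene carbonyl carbon bonding to the terminal alkyne carbon as for other 1-alkynes.

Step 9
Reactants: 14 4,4-dichloro-3-methylcyclobut-2-en-1-one
Product: 15 3-methylcyclobut-2-en-1-one
Conditions: Zn dust, AcOH, TMEDA, EtOH, 0 °C to rt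
Reagents that add atoms: none
Why: zinc-mediated reductive dechlorination of an α,α-dichloro ketone, buffered with TMEDA/AcOH to suppress double-bond transposition; the volatile product is kept as a solution.

Step 10
Reactants: 12 {[3-(benzyloxy)-2-(ethynyloxy)-5-methoxyphenyl]methoxy}(tert-butyl)dimethylsilane; 15 3-methylcyclobut-2-en-1-one
Product: 20 3-[2-(benzyloxy)-6-{[(tert-butyldimethylsilyl)oxy]methyl}-4-methoxyphenoxy]-5-methylphenol, via vinylketene 16 (not isolated), via vinylcyclobutenone 17 (not isolated), via dienylketene 18 (not isolated), via cyclohexadienone 19 (not isolated)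
Conditions: 15 (2 equiv), toluene, 80 °C, sealed tube; then K2CO3, MeOH, rt (cleaves any aryl ester formed from excess ketene)
Reagents that add atoms: none
Why: At 80 °C cyclobutenone 15 opens reversibly (4π) to vinylketene 16, whose ketene C=C adds [2+2] to the electron-rich ynol ether 12 to give 17; a second 4π opening to the (E)-dienylketene 18 and 6π electrocyclisation give cyclohexadienone 19, which tautomerises to phenol 20. The closest known reaction type is the Danheiser benzannulation of cyclobutenones with alkoxy- and siloxyacetylenes to resorcinol monoethers. Ring B, the only ring formed, closes by thermal 6π electrocyclisation of the dienylketene (bond C3′–C4′) after C2′–C3′ and C1′–C6′ have been made in the ketene–alkyne [2+2]. No stereocentre appears in 20, since the sp3 carbon of 17 is lost on ring opening. The step needs the regiochemistry of the [2+2]: the oxygen lone pair of 12 makes the terminal alkyne carbon nucleophilic, so it bonds to the ketene carbonyl carbon, which puts the aryloxy group meta to the new OH and the CH3 meta to both. The bulky di-ortho-substituted ring A sits on oxygen, two atoms away from the reacting carbons, and the benzyl and silyl ethers are inert to ketenes at this temperature.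

Step 11
Reactants: 20 3-[2-(benzyloxy)-6-{[(tert-butyldimethylsilyl)oxy]methyl}-4-methoxyphenoxy]-5-methylphenol
Product: 21 3-{[(tert-butyldimethylsilyl)oxy]methyl}-2-(3-hydroxy-5-methylphenoxy)-5-methoxyphenol
Conditions: H2 (1 atm), 10% Pd/C, EtOAc, rt
Reagents that add atoms: none
Why: catalytic hydrogenolysis of the aryl benzyl ether; under neutral conditions the benzylic C–O bond of the silyl ether and the diaryl ether should not be cleaved.

Step 12
Reactants: 21 3-{[(tert-butyldimethylsilyl)oxy]methyl}-2-(3-hydroxy-5-methylphenoxy)-5-methoxyphenol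
Product: 22 3-(hydroxymethyl)-2-(3-hydroxy-5-methylphenoxy)-5-methoxyphenol
Conditions: TBAF, AcOH, THF, 0 °C to rt
Reagents that add atoms: none
Why: fluoride-induced cleavage of the primary silyl ether, buffered with acetic acid so that the electron-rich phenols are not kept as air-sensitive phenoxides.

Step 13
Reactants: 22 3-(hydroxymethyl)-2-(3-hydroxy-5-methylphenoxy)-5-methoxyphenol; 23 palmitic acid
Product: 24 betaethrin H
Conditions: Novozym 435 (immobilised Candida antarctica lipase B), 4 Å MS, 2-methyl-2-butanol, 45 °C
Reagents that add atoms: none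
Why: lipase-catalysed esterification acylates primary alcohols but not phenols, as in the enzymatic esterification of vanillyl alcohol with fatty acids, so both phenols stay free without protection.

**Compound list**
1 | 2-hydroxy-4-methoxybenzaldehyde | COc1ccc(C=O)c(O)c1 | starting material
2 | 2-(benzyloxy)-4-methoxybenzaldehyde | COc1ccc(C=O)c(OCc2ccccc2)c1 | intermediate
3 | 2-(benzyloxy)-4-methoxyphenyl formate | COc1ccc(OC=O)c(OCc2ccccc2)c1 | intermediate
4 | 2-(benzyloxy)-4-methoxyphenol | COc1ccc(O)c(OCc2ccccc2)c1 | intermediate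
5 | 3-(benzyloxy)-2-hydroxy-5-methoxybenzaldehyde | COc1cc(C=O)c(O)c(OCc2ccccc2)c1 | intermediate
6 | 2-(benzyloxy)-6-(hydroxymethyl)-4-methoxyphenol | COc1cc(CO)c(O)c(OCc2ccccc2)c1 | intermediate
7 | 2-(benzyloxy)-6-{[(tert-butyldimethylsilyl)oxy]methyl}-4-methoxyphenol | COc1cc(CO[Si](C)(C)C(C)(C)C)c(O)c(OCc2ccccc2)c1 | intermediate
8 | trichloroethylene | ClC=C(Cl)Cl | starting material
9 | {[3-(benzyloxy)-2-{[(E)-1,2-dichloroethenyl]oxy}-5-methoxyphenyl]methoxy}(tert-butyl)dimethylsilane | COc1cc(CO[Si](C)(C)C(C)(C)C)c(O/C(Cl)=C\Cl)c(OCc2ccccc2)c1 | intermediate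
10 | {[3-(benzyloxy)-2-[(chloroethynyl)oxy]-5-methoxyphenyl]methoxy}(tert-butyl)dimethylsilane | COc1cc(CO[Si](C)(C)C(C)(C)C)c(OC#CCl)c(OCc2ccccc2)c1 | intermediate
11 | lithium 2-[2-(benzyloxy)-6-{[(tert-butyldimethylsilyl)oxy]methyl}-4-methoxyphenoxy]ethyn-1-ide | COc1cc(CO[Si](C)(C)C(C)(C)C)c(OC#C[Li])c(OCc2ccccc2)c1 | intermediate
12 | {[3-(benzyloxy)-2-(ethynyloxy)-5-methoxyphenyl]methoxy}(tert-butyl)dimethylsilane | COc1cc(CO[Si](C)(C)C(C)(C)C)c(OC#C)c(OCc2ccccc2)c1 | intermediate
13 | propyne | CC#C | starting material
14 | 4,4-dichloro-3-methylcyclobut-2-en-1-one | CC1=CC(=O)C1(Cl)Cl | intermediate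
15 | 3-methylcyclobut-2-en-1-one | CC1=CC(=O)C1 | intermediate
16 | 3-methylbuta-1,3-dien-1-one (isopropenylketene) | CC(=C)C=C=O | intermediate
17 | 3-[2-(benzyloxy)-6-{[(tert-butyldimethylsilyl)oxy]methyl}-4-methoxyphenoxy]-4-(prop-1-en-2-yl)cyclobut-2-en-1-one (racemic) | CC(=C)C1C(=O)C=C1Oc1c(CO[Si](C)(C)C(C)(C)C)cc(OC)cc1OCc1ccccc1 | intermediate
18 | (3E)-3-[2-(benzyloxy)-6-{[(tert-butyldimethylsilyl)oxy]methyl}-4-methoxyphenoxy]-5-methylhexa-1,3,5-trien-1-one | C=C(C)/C=C(\C=C=O)Oc1c(CO[Si](C)(C)C(C)(C)C)cc(OC)cc1OCc1ccccc1 | intermediate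
19 | 3-[2-(benzyloxy)-6-{[(tert-butyldimethylsilyl)oxy]methyl}-4-methoxyphenoxy]-5-methylcyclohexa-2,4-dien-1-one | CC1=CC(Oc2c(CO[Si](C)(C)C(C)(C)C)cc(OC)cc2OCc2ccccc2)=CC(=O)C1 | intermediate
20 | 3-[2-(benzyloxy)-6-{[(tert-butyldimethylsilyl)oxy]methyl}-4-methoxyphenoxy]-5-methylphenol | Cc1cc(O)cc(Oc2c(CO[Si](C)(C)C(C)(C)C)cc(OC)cc2OCc2ccccc2)c1 | intermediate
21 | 3-{[(tert-butyldimethylsilyl)oxy]methyl}-2-(3-hydroxy-5-methylphenoxy)-5-methoxyphenol | Cc1cc(O)cc(Oc2c(CO[Si](C)(C)C(C)(C)C)cc(OC)cc2O)c1 | intermediate
22 | 3-(hydroxymethyl)-2-(3-hydroxy-5-methylphenoxy)-5-methoxyphenol | Cc1cc(O)cc(Oc2c(CO)cc(OC)cc2O)c1 | intermediate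
23 | palmitic acid (hexadecanoic acid) | CCCCCCCCCCCCCCCC(=O)O | starting material
24 | betaethrin H, [3-hydroxy-2-(3-hydroxy-5-methylphenoxy)-5-methoxyphenyl]methyl hexadecanoate | CCCCCCCCCCCCCCCC(=O)OCc1cc(OC)cc(O)c1Oc1cc(C)cc(O)c1 | target

**Step count and risks**
Total: 13 steps. Longest linear sequence: 11 steps (steps 1–7 and 10–13 from compound 1); the cyclobutenone branch (steps 8–9) joins at step 10.

Most likely to fail:

1. Step 10. The [2+2] capture of vinylketene 16 by the aryl ynol ether, which is less nucleophilic than an alkyl ynol ether, may be outrun at 80 °C by ketene dimerisation and thermal oligomerisation of the ynol ether. The fallback sets out from 12 and makes the same vinylketene at room temperature by photochemical Wolff rearrangement of 1-diazo-3-methylbut-3-en-2-one F1. F1 would be prepared from commercial 3-methylbut-3-en-2-one by detrifluoroacetylative diazo transfer (LiHMDS, CF3CO2CH2CF3, THF, −78 °C; then MsN3, Et3N, MeCN). Irradiation of F1 with 12 in CH2Cl2 at rt should let the [2+2] to 17 take place while the ynol ether is still intact. Brief warming in toluene at 80 °C would then carry 17 through 18 and 19, and the route is rejoined at 20.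

2. Step 7. The terminal aryl ethynyl ether may polymerise or hydrate during work-up and concentration, or the excess n-BuLi may lithiate the benzylic or aryl positions. The fallback sets out from 7 and attaches an intact ring B by copper-catalysed Ullmann-type diaryl ether coupling, a method known to tolerate 2,6-disubstituted phenols. Phenol 7 would be coupled with 1-(benzyloxy)-3-bromo-5-methylbenzene F2 (from commercial 3-bromo-5-methylphenol, BnBr, K2CO3) using CuI, picolinic acid and K3PO4 in DMSO at 90 °C. This should give {[3-(benzyloxy)-2-[3-(benzyloxy)-5-methylphenoxy]-5-methoxyphenyl]methoxy}(tert-butyl)dimethylsilane F3. Hydrogenolysis of both benzyl ethers (H2, Pd/C, EtOAc) returns the route at 21.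

3. Step 13. Acyl transfer may be slow or incomplete because the ortho-aryloxy group hinders access of the benzylic alcohol to the enzyme's active site. The fallback sets out from 22 and replaces enzymatic acyl transfer by activation of the alcohol: Mitsunobu esterification with palmitic acid 23 (PPh3, DIAD, THF, 0 °C), which is known to esterify phenolic benzyl alcohols chemoselectively. Only the primary alcohol forms an alkoxyphosphonium ion and the carboxylate, not the less acidic phenols, is the nucleophile. The route is rejoined directly at 24, and the fallback makes no new compound (F0).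

**Further compounds**
F1 | step 10 | 1-diazo-3-methylbut-3-en-2-one | C=C(C)C(=O)C=[N+]=[N-]
F2 | step 7 | 1-(benzyloxy)-3-bromo-5-methylbenzene | Cc1cc(Br)cc(OCc2ccccc2)c1
F3 | step 7 | {[3-(benzyloxy)-2-[3-(benzyloxy)-5-methylphenoxy]-5-methoxyphenyl]methoxy}(tert-butyl)dimethylsilane | Cc1cc(OCc2ccccc2)cc(Oc2c(CO[Si](C)(C)C(C)(C)C)cc(OC)cc2OCc2ccccc2)c1
F0 | step 13 | none | none
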